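(The numbers in the tables are calculated with made-up constants; scatter was added.)

Every unit of starting material charged either stays or ends in target, cross product or self-condensation product, so the next run is a choice of where those units go. The choice here is the manner of charging: second substrate fed (alder), starting material fed (maple), or everything at the start (cedar).

| flask | starting material | second substrate | solid reagent | remark | time |
|---|---|---|---|---|---|
| blue | 0.14 M | 2 equiv | 1.5 equiv | run made earlier |  |
| amber | 0.14 M | 2 equiv | 0.75 equiv | run made earlier |  |
| red | 0.14 M | 2 equiv | 1.1 equiv | run made earlier |  |
| grey | 0.21 M | 2 equiv | 1.5 equiv | run made earlier |  |
| alder | 0.14 M | 2.00 equiv (fed, over 15 min) | 1.50 equiv | all else is in the flask from the start; the feed brings no volume worth counting | 20 min |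
| maple | 0.14 M (fed, over 15 min) | 2.00 equiv | 1.50 equiv | all else is in the flask from the start; the feed brings no volume worth counting | 20 min |
| cedar | 0.14 M | 2.00 equiv | 1.50 equiv | everything together at the start | 20 min |

- blue (time / min: self-condensation product / %, target / %): 2.50: 25, 4; 5.00: 36, 11; 8.00: 39, 15; 10.0: 41, 19; 12.0: 41, 21
- amber (time / min: self-condensation product / %, target / %): 2.00: 21, 0; 6.00: 35, 10; 12.0: 40, 21; 15.0: 42, 20; 25.0: 41, 25
- red (time / min: self-condensation product / %, target / %): 5.00: 34, 10; 10.0: 38, 19; 15.0: 40, 23; 20.0: 42, 26; 25.0: 39, 25
- grey (time / min: self-condensation product / %, target / %): 2.00: 28, 4; 4.00: 38, 5; 6.00: 43, 8; 12.0: 44, 14; 25.0: 42, 15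

(readings scatter by 1.5 percentage points)

- percent here means starting material units held: one self-condensation product counts as two
- solid reagent is a solid; its amount is given per volume of the solution
- what was read earlier has a scatter of 1.5 percentage points, one standard deviation
- reactions considered so far: starting material + partner -> target; second substrate + partner -> second product; starting material + second substrate -> cross product; 2 starting material -> self-condensation product; solid reagent <-> partner
- at the start none of the solid reagent is in solution

- the flask with the highest amount of self-condensation product, in percent of the starting material charged ("all alike" if they lie within 1.5 percentage points) (alder / maple / cedar / all alike)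
- final self-condensation product, as a percentage of the starting material charged, in alder
- final self-condensation product, as a percentage of the starting material charged, in maple
- final self-condensation product, as a percentage of the starting material charged, in cedar

Let the level be the starting material left, as a fraction of the charge. It falls by a self-loss proportional to level squared, with coefficient a, and by a pseudo-first-order loss into target and cross product, taken here as constant in time. Let c be the level at which these two losses are equal. Of the units leaving at a given level, self-condensation takes

share = level / (level + c)

Integrating this share from the full charge down to nothing removes time:

plateau = 1 − c ln(1 + 1/c)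

Near these readings the logarithm is close to one, so blue's late reading gives the crossover level, the level of equal losses, as 59.0% of the charge.

Blue's first reading, doubled to allow for the level falling over that interval, gives a = 0.200 min⁻¹. Maple's feed, 0.0667 min⁻¹, then puts the level, in this reckoning, where feed equals both losses:

level = (c/2) (√(1 + 4 × feed/(a c²)) − 1) = 35.3%

The share there is 37.5%, an estimate from above for maple, whose level must first rise. Cedar is blue's recipe, and maple's estimate lies below blue's late reading, so this reckoning takes maple as the charge to try against self-condensation.

The forecast names alder as highest, with alder 52%, maple 25% and cedar 41%, and says of maple “second-order self-condensation is suppressed”. Its maple figure stands lower than this reckoning's estimate.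

The flasks give 52.6% in alder, 19.3% in maple and 40.4% in cedar, so alder is highest.

    starting material + partner → target (k = 0.101 L mol⁻¹ s⁻¹)
    second substrate + partner → second product (k = 0.00373 L mol⁻¹ s⁻¹)
    starting material + second substrate → cross product (k = 0.00458 L mol⁻¹ s⁻¹)
    2 starting material → self-condensation product (k = 0.0106 L mol⁻¹ s⁻¹)
    solid reagent ⇌ partner, rate k5*(cs5 - [partner]) while solid is left; crystals form when [partner] > cs5 (solubility = 0.110 M, k = 7.69 × 10⁻⁴ s⁻¹)

In maple, starting material stood at 28.3% after 10.0 min, with partner at 0.0152 M, and self-condensation product reached 15.7% as the feed ended at 15.0 min. With mean second substrate 0.261 M, maple's crossover level comes to 91.9% of the charge, where blue's reading gave 59.0%; the share at that moment's level, times the starting material consumed, gives 20.8%. Maple's neighbour with 5.00 equiv of second substrate has, from the amounts at its end, a crossover level of 150%, and the share at the level its feed sets, times the starting material consumed, gives 11.9%; that flask holds 10.8%.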